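**Plan**
- Retrosynthesis: the CH2–aryl bond between rings B and C is cut first (aminomethyl transfer). Ring A is then cut at C1–C2 and C4–C5 (locants of 2-butanoyl-3,5-dihydroxy-4,4-dimethyl-6-benzylcyclohexa-2,5-dien-1-one). Last, the CH2 between rings C and D is cut.
- Enabling feature: ring A is a 2-acylcyclohexane-1,3,5-trione that cannot aromatise. C1, C6 and C5 are a benzylmalonyl unit (two acyl carbons). C2, C3 and C4 with the butanoyl group are 2-methyloctane-3,5-dione, whose central carbon C2 and isopropyl carbon C4 are both enol carbons.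
- Forward: ring B is carried as its tribenzyl ether with the bridge CH2 already on a malonic carbon (9 to 16). Ring A is then built around that carbon in one [3+3] double C-acylation with the 1-amino-3-siloxydiene 6, so the A–CH2–B bridge never depends on formaldehyde selectivity.
- Rings D and C are joined by aminomethylation and amine-for-arene exchange. The dimer is aminomethylated again and united with debenzylated A–CH2–B. In each coupling, each partner has a single reactive ring carbon.
- Stereochemistry: the target has no stereocentre. The E geometry of 4 and 6 comes from the conjugate addition and disappears in step 9.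

Key step: step 9

Remark: ring A is written as one enol tautomer of the trione; all tautomers are treated as one compound. Compounds 7, 21 and 25 are taken as commercially available.

**Step 1**
Reactants: 1 pent-1-yne; 2 2-methylpropanoyl chloride
Product: 3 2-methyloct-4-yn-3-one
Conditions: PdCl2(PPh3)2 (2 mol %), CuI (4 mol %), Et3N (1.2 equiv), THF, rt
Reagents that add atoms: none
Why: Acyl Sonogashira coupling of a terminal alkyne with an acid chloride should give the ynone directly, with the carbonyl next to the isopropyl group.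

**Step 2**
Reactants: 3 2-methyloct-4-yn-3-one
Product: 4 (4E)-2-methyl-5-(pyrrolidin-1-yl)oct-4-en-3-one
Conditions: pyrrolidine (1.1 equiv), EtOH, rt
Reagents that add atoms: pyrrolidine (C1CCNC1)
Why: Conjugate (aza-Michael) addition of a secondary amine to the ynone should put nitrogen on the propyl-bearing carbon only and give the thermodynamically preferred E vinylogous amide (nitrogen trans to the acyl group).

**Step 3**
Reactants: 4 (4E)-2-methyl-5-(pyrrolidin-1-yl)oct-4-en-3-one
Product: 6 1-[(4E)-3-(tert-butyldimethylsilyloxy)-2-methylocta-2,4-dien-5-yl]pyrrolidine, via potassium dienolate 5 (not isolated)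
Conditions: KN(SiMe3)2 (1.05 equiv), THF, −78 °C; then t-BuMe2SiCl, −78 °C → rt
Reagents that add atoms: tert-butyldimethylsilyl chloride (CC(C)(C)[Si](C)(C)Cl)
Why: Kinetic α′-deprotonation of a tertiary vinylogous amide followed by O-silylation is the established entry to 1-amino-3-siloxy-1,3-dienes; the enamine geometry is kept and the new CMe2 terminus has no geometry.

**Step 4**
Reactants: 7 1,3,5-tris(benzyloxy)benzene
Product: 9 2,4,6-tris(benzyloxy)benzaldehyde, via iminium chloride 8 (not isolated)
Conditions: POCl3 (1.2 equiv), DMF, 0 °C → rt; then H2O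
Reagents that add atoms: N,N-dimethylformamide (CN(C)C=O); water (O)
Why: Vilsmeier–Haack formylation of the symmetrical, strongly activated trialkoxybenzene should stop after one formyl group because the iminium substituent deactivates the ring.

**Step 5**
Reactants: 9 2,4,6-tris(benzyloxy)benzaldehyde; 10 2,2-dimethyl-1,3-dioxane-4,6-dione (Meldrum's acid)
Product: 12 5-{[2,4,6-tris(benzyloxy)phenyl]methyl}-2,2-dimethyl-1,3-dioxane-4,6-dione, via arylidene Meldrum's acid 11 (not isolated)
Conditions: diethyl 2,6-dimethyl-1,4-dihydropyridine-3,5-dicarboxylate (1.1 equiv), L-proline (20 mol %), EtOH, rt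
Reagents that add atoms: none
Why: Knoevenagel condensation followed in the same flask by transfer hydrogenation of the electron-poor alkylidene (organocatalytic reductive alkylation) should give the mono-benzylated Meldrum's acid; no stereocentre arises.

**Step 6**
Reactants: 12 5-{[2,4,6-tris(benzyloxy)phenyl]methyl}-2,2-dimethyl-1,3-dioxane-4,6-dione; 13 butanoic acid
Product: 14 5-{[2,4,6-tris(benzyloxy)-3-butanoylphenyl]methyl}-2,2-dimethyl-1,3-dioxane-4,6-dione
Conditions: (CF3CO)2O (2.0 equiv), 85% H3PO4 (cat.), CH2Cl2, 0 °C → rt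
Reagents that add atoms: none
Why: Friedel–Crafts acylation by the mixed butanoic trifluoroacetic anhydride needs no metal Lewis acid, so the benzyl ethers should survive; the two free ring positions are equivalent and the first ketone deactivates the ring against a second.

**Step 7**
Reactants: 14 5-{[2,4,6-tris(benzyloxy)-3-butanoylphenyl]methyl}-2,2-dimethyl-1,3-dioxane-4,6-dione
Product: 15 2-{[2,4,6-tris(benzyloxy)-3-butanoylphenyl]methyl}propanedioic acid
Conditions: 3 M HCl, THF, 50 °C
Reagents that add atoms: water (O)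
Why: Acid hydrolysis of the cyclic acylal should release the malonic acid and acetone well below the temperature of decarboxylation; the ketone and benzyl ethers are inert.

**Step 8**
Reactants: 15 2-{[2,4,6-tris(benzyloxy)-3-butanoylphenyl]methyl}propanedioic acid
Product: 16 2-{[2,4,6-tris(benzyloxy)-3-butanoylphenyl]methyl}propanedioyl dichloride
Conditions: (COCl)2 (2.5 equiv), DMF (cat.), CH2Cl2, 0 °C → rt; evaporated and used crude
Reagents that add atoms: oxalyl chloride (O=C(Cl)C(Cl)=O)
Why: Chloroiminium-catalysed conversion of both carboxylic acids into acid chlorides at or below rt should leave the hindered aryl ketone and the ethers untouched.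

**Step 9**
Reactants: 6 1-[(4E)-3-(tert-butyldimethylsilyloxy)-2-methylocta-2,4-dien-5-yl]pyrrolidine; 16 2-{[2,4,6-tris(benzyloxy)-3-butanoylphenyl]methyl}propanedioyl dichloride
Product: 19 2-butanoyl-6-{[2,4,6-tris(benzyloxy)-3-butanoylphenyl]methyl}-3,5-dihydroxy-4,4-dimethylcyclohexa-2,5-dien-1-one, via open-chain acyl chloride 17 (not isolated), via enaminotrione 18 (not isolated)
Conditions: 6 (1.1 equiv), 2,6-lutidine (1.2 equiv), CH2Cl2, −78 °C → rt; then 2 M HCl, THF, 40 °C
Reagents that add atoms: water (O)
Why: Proposed new method: diene 6 is a pure carbon 1,3-dinucleophile (the CMe2 terminus of its silyl enol ether and its enamine carbon, with oxygen capped by silicon and nitrogen tertiary) and 16 is a symmetrical 1,3-diacyl donor, so C-acylation at the CMe2 terminus with loss of the silyl group as its chloride gives 17, whose vinylogous amide carbon then acylates on the second acid chloride to close ring A as 18, and aqueous acid hydrolyses the exocyclic vinylogous amide of 18 to the butanoyl ketone. The closest known reaction types are the [3+3] cyclisations of 1,3-bis(silyl enol ethers) with 1,3-dielectrophiles, the cyclocondensations of malonyl dichlorides with 1,3-dinucleophiles, and the C-acylation of enaminones and silyl dienol ethers by acid chlorides. Ring A closes by a 6-(enolexo)-exo-trig acyl substitution. No stereocentre is created, because the labile malonyl carbon of 17 becomes an enol carbon of the trione and the E enamine geometry is lost on hydrolysis. The selectivities needed are carbon over oxygen acylation and the correct pairing of ring atoms: the first enol oxygen is blocked by silicon, the nucleophilic carbons were fixed when 6 was made, the two acid chlorides of 16 are equivalent so either order of bond formation gives the same ring, and a lactone formed through the enaminone oxygen would be an O-acyl vinylogous iminium salt that can return its acyl group, whereas the C-acylated product is drained by loss of a proton to the stabilised trione.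

**Step 10**
Reactants: 19 2-butanoyl-6-{[2,4,6-tris(benzyloxy)-3-butanoylphenyl]methyl}-3,5-dihydroxy-4,4-dimethylcyclohexa-2,5-dien-1-one
Product: 20 2-butanoyl-6-[(3-butanoyl-2,4,6-trihydroxyphenyl)methyl]-3,5-dihydroxy-4,4-dimethylcyclohexa-2,5-dien-1-one
Conditions: H2 (1 atm), 10% Pd/C, EtOAc–MeOH, rt
Reagents that add atoms: none
Why: Hydrogenolysis of the three benzyl aryl ethers; the hydrogen-bonded aryl ketone, the enolised trione and the bridging CH2 should be inert under these conditions.

**Step 11**
Reactants: 21 2-methylbenzene-1,3,5-triol; 22 butanoyl chloride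
Product: 23 1-(2,4,6-trihydroxy-3-methylphenyl)butan-1-one
Conditions: AlCl3 (3.5 equiv), PhNO2–CH2Cl2, 0 → 45 °C; then ice, 1 M HCl
Reagents that add atoms: none
Why: Friedel–Crafts acylation of the phloroglucinol nucleus at one of its two equivalent free positions; the acyl group deactivates the ring against a second acylation.

**Step 12**
Reactants: 23 1-(2,4,6-trihydroxy-3-methylphenyl)butan-1-one
Product: 24 1-{3-[(dimethylamino)methyl]-2,4,6-trihydroxy-5-methylphenyl}butan-1-one
Conditions: CH2(NMe2)2 (1.1 equiv), 1,4-dioxane, rt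
Reagents that add atoms: N,N,N',N'-tetramethylmethanediamine (CN(C)CN(C)C)
Why: Mannich aminomethylation by the aminal, which the acidic phenol itself ionises, can occur only at the single free ring carbon.

**Step 13**
Reactants: 24 1-{3-[(dimethylamino)methyl]-2,4,6-trihydroxy-5-methylphenyl}butan-1-one; 25 1-(2,4,6-trihydroxyphenyl)butan-1-one (4 equiv)
Product: 27 1-{3-[(3-butanoyl-2,4,6-trihydroxyphenyl)methyl]-2,4,6-trihydroxy-5-methylphenyl}butan-1-one, via quinone methide 26 (not isolated)
Conditions: 1,4-dioxane, 100 °C, N2 stream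
Reagents that add atoms: none
Why: Thermal loss of dimethylamine from the phenolic Mannich base should give an ortho-quinone methide that is captured by C-nucleophilic 25 (Michael addition and rearomatisation); 24 has no free ring carbon and cannot self-condense, and the excess of 25 suppresses double alkylation.

**Step 14**
Reactants: 27 1-{3-[(3-butanoyl-2,4,6-trihydroxyphenyl)methyl]-2,4,6-trihydroxy-5-methylphenyl}butan-1-one
Product: 28 1-{3-[(3-butanoyl-5-[(dimethylamino)methyl]-2,4,6-trihydroxyphenyl)methyl]-2,4,6-trihydroxy-5-methylphenyl}butan-1-one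
Conditions: CH2(NMe2)2 (1.1 equiv), 1,4-dioxane, rt
Reagents that add atoms: N,N,N',N'-tetramethylmethanediamine (CN(C)CN(C)C)
Why: Mannich aminomethylation at the only unsubstituted aromatic carbon of 27, on ring C.

**Step 15**
Reactants: 20 2-butanoyl-6-[(3-butanoyl-2,4,6-trihydroxyphenyl)methyl]-3,5-dihydroxy-4,4-dimethylcyclohexa-2,5-dien-1-one; 28 the aminomethylated C–D dimer
Product: 30 2-butanoyl-6-{[3-butanoyl-5-({3-butanoyl-5-[(3-butanoyl-2,4,6-trihydroxy-5-methylphenyl)methyl]-2,4,6-trihydroxyphenyl}methyl)-2,4,6-trihydroxyphenyl]methyl}-3,5-dihydroxy-4,4-dimethylcyclohexa-2,5-dien-1-one, via quinone methide 29 (not isolated)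
Conditions: 1,4-dioxane, 90 °C, N2 stream
Reagents that add atoms: none
Why: The same elimination–Michael addition sequence; 28 has no free ring carbon and 20 has exactly one (on ring B), so only the B–CH2–C bond can form, and the acidic ring A enol of 20 protonates the amine and assists its departure.

**Compound list**
1 | pent-1-yne | CCCC#C | starting material
2 | 2-methylpropanoyl chloride | CC(C)C(Cl)=O | starting material
3 | 2-methyloct-4-yn-3-one | CCCC#CC(=O)C(C)C | intermediate
4 | (4E)-2-methyl-5-(pyrrolidin-1-yl)oct-4-en-3-one | CCC/C(=C\C(=O)C(C)C)N1CCCC1 | intermediate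
5 | potassium (4E)-2-methyl-5-(pyrrolidin-1-yl)octa-2,4-dien-3-olate | CCC/C(=C\C([O-])=C(C)C)N1CCCC1.[K+] | intermediate
6 | 1-[(4E)-3-(tert-butyldimethylsilyloxy)-2-methylocta-2,4-dien-5-yl]pyrrolidine | CCC/C(=C\C(O[Si](C)(C)C(C)(C)C)=C(C)C)N1CCCC1 | intermediate
7 | 1,3,5-tris(benzyloxy)benzene | c1ccc(COc2cc(OCc3ccccc3)cc(OCc3ccccc3)c2)cc1 | starting material
8 | N-{[2,4,6-tris(benzyloxy)phenyl]methylidene}-N-methylmethanaminium chloride | C[N+](C)=Cc1c(OCc2ccccc2)cc(OCc2ccccc2)cc1OCc1ccccc1.[Cl-] | intermediate
9 | 2,4,6-tris(benzyloxy)benzaldehyde | O=Cc1c(OCc2ccccc2)cc(OCc2ccccc2)cc1OCc1ccccc1 | intermediate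
10 | 2,2-dimethyl-1,3-dioxane-4,6-dione (Meldrum's acid) | CC1(C)OC(=O)CC(=O)O1 | starting material
11 | 5-{[2,4,6-tris(benzyloxy)phenyl]methylidene}-2,2-dimethyl-1,3-dioxane-4,6-dione | CC1(C)OC(=O)C(=Cc2c(OCc3ccccc3)cc(OCc3ccccc3)cc2OCc2ccccc2)C(=O)O1 | intermediate
12 | 5-{[2,4,6-tris(benzyloxy)phenyl]methyl}-2,2-dimethyl-1,3-dioxane-4,6-dione | CC1(C)OC(=O)C(Cc2c(OCc3ccccc3)cc(OCc3ccccc3)cc2OCc2ccccc2)C(=O)O1 | intermediate
13 | butanoic acid | CCCC(=O)O | starting material
14 | 5-{[2,4,6-tris(benzyloxy)-3-butanoylphenyl]methyl}-2,2-dimethyl-1,3-dioxane-4,6-dione | CCCC(=O)c1c(OCc2ccccc2)cc(OCc2ccccc2)c(CC2C(=O)OC(C)(C)OC2=O)c1OCc1ccccc1 | intermediate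
15 | 2-{[2,4,6-tris(benzyloxy)-3-butanoylphenyl]methyl}propanedioic acid | CCCC(=O)c1c(OCc2ccccc2)cc(OCc2ccccc2)c(CC(C(=O)O)C(=O)O)c1OCc1ccccc1 | intermediate
16 | 2-{[2,4,6-tris(benzyloxy)-3-butanoylphenyl]methyl}propanedioyl dichloride | CCCC(=O)c1c(OCc2ccccc2)cc(OCc2ccccc2)c(CC(C(Cl)=O)C(Cl)=O)c1OCc1ccccc1 | intermediate
17 | (6E)-2-{[2,4,6-tris(benzyloxy)-3-butanoylphenyl]methyl}-4,4-dimethyl-3,5-dioxo-7-(pyrrolidin-1-yl)dec-6-enoyl chloride (racemic at the enolisable C2) | CCC/C(=C\C(=O)C(C)(C)C(=O)C(Cc1c(OCc2ccccc2)cc(OCc2ccccc2)c(C(=O)CCC)c1OCc1ccccc1)C(Cl)=O)N1CCCC1 | intermediate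
18 | 6-{[2,4,6-tris(benzyloxy)-3-butanoylphenyl]methyl}-4,4-dimethyl-2-[1-(pyrrolidin-1-yl)butylidene]cyclohexane-1,3,5-trione, drawn as its iminium enolate form | CCCC(=[N+]1CCCC1)C1=C([O-])C(C)(C)C(O)=C(Cc2c(OCc3ccccc3)cc(OCc3ccccc3)c(C(=O)CCC)c2OCc2ccccc2)C1=O | intermediate
19 | 2-butanoyl-6-{[2,4,6-tris(benzyloxy)-3-butanoylphenyl]methyl}-3,5-dihydroxy-4,4-dimethylcyclohexa-2,5-dien-1-one | CCCC(=O)C1=C(O)C(C)(C)C(O)=C(Cc2c(OCc3ccccc3)cc(OCc3ccccc3)c(C(=O)CCC)c2OCc2ccccc2)C1=O | intermediate
20 | 2-butanoyl-6-[(3-butanoyl-2,4,6-trihydroxyphenyl)methyl]-3,5-dihydroxy-4,4-dimethylcyclohexa-2,5-dien-1-one | CCCC(=O)C1=C(O)C(C)(C)C(O)=C(Cc2c(O)cc(O)c(C(=O)CCC)c2O)C1=O | intermediate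
21 | 2-methylbenzene-1,3,5-triol | Cc1c(O)cc(O)cc1O | starting material
22 | butanoyl chloride | CCCC(Cl)=O | starting material
23 | 1-(2,4,6-trihydroxy-3-methylphenyl)butan-1-one | CCCC(=O)c1c(O)cc(O)c(C)c1O | intermediate
24 | 1-{3-[(dimethylamino)methyl]-2,4,6-trihydroxy-5-methylphenyl}butan-1-one | CCCC(=O)c1c(O)c(C)c(O)c(CN(C)C)c1O | intermediate
25 | 1-(2,4,6-trihydroxyphenyl)butan-1-one | CCCC(=O)c1c(O)cc(O)cc1O | starting material
26 | 2-butanoyl-3,5-dihydroxy-4-methyl-6-methylidenecyclohexa-2,4-dien-1-one | C=C1C(=O)C(C(=O)CCC)=C(O)C(C)=C1O | intermediate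
27 | 1-{3-[(3-butanoyl-2,4,6-trihydroxyphenyl)methyl]-2,4,6-trihydroxy-5-methylphenyl}butan-1-one | CCCC(=O)c1c(O)c(C)c(O)c(Cc2c(O)cc(O)c(C(=O)CCC)c2O)c1O | intermediate
28 | 1-{3-[(3-butanoyl-5-[(dimethylamino)methyl]-2,4,6-trihydroxyphenyl)methyl]-2,4,6-trihydroxy-5-methylphenyl}butan-1-one | CCCC(=O)c1c(O)c(C)c(O)c(Cc2c(O)c(CN(C)C)c(O)c(C(=O)CCC)c2O)c1O | intermediate
29 | 2-butanoyl-4-[(3-butanoyl-2,4,6-trihydroxy-5-methylphenyl)methyl]-3,5-dihydroxy-6-methylidenecyclohexa-2,4-dien-1-one | CCCC(=O)c1c(O)c(C)c(O)c(CC2=C(O)C(=C)C(=O)C(C(=O)CCC)=C2O)c1O | intermediate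
30 | 2-butanoyl-6-{[3-butanoyl-5-({3-butanoyl-5-[(3-butanoyl-2,4,6-trihydroxy-5-methylphenyl)methyl]-2,4,6-trihydroxyphenyl}methyl)-2,4,6-trihydroxyphenyl]methyl}-3,5-dihydroxy-4,4-dimethylcyclohexa-2,5-dien-1-one | CCCC(=O)C1=C(O)C(C)(C)C(O)=C(Cc2c(O)c(Cc3c(O)c(Cc4c(O)c(C)c(O)c(C(=O)CCC)c4O)c(O)c(C(=O)CCC)c3O)c(O)c(C(=O)CCC)c2O)C1=O | target

**Totals and risks**
Total steps: 15. Longest linear sequence: 8 steps (steps 4, 5, 6, 7, 8, 9, 10, 15).

Step 9 (proposed new method). The ring closure may go through oxygen and give a pyrandione lactone instead of the carbocycle. The diene may be protodesilylated by the acidic malonyl C–H or by HCl before it acylates. Attack at the hindered CMe2 terminus may be too slow. Fallback with known chemistry, setting out from 25: geminal C-methylation (MeI, NaOMe, MeOH) should give 2-butanoyl-3,5-dihydroxy-4,4-dimethylcyclohexa-2,5-dien-1-one F1. Aminomethylation with CH2(NMe2)2 should give its 6-[(dimethylamino)methyl] derivative F2. Heating F2 with an excess of 25 in dioxane should transfer the methylene unit and return to the route at 20.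

Step 3. Deprotonation may occur at the allylic CH2 of the propyl group instead of the hindered isopropyl CH, which would give a regioisomeric diene. Fallback setting out from 1: the same palladium/copper acylation with 2-methylprop-2-enoyl chloride should give 2-methyloct-1-en-4-yn-3-one F3. Pyrrolidine should add to the ynone terminus to give (4E)-2-methyl-5-(pyrrolidin-1-yl)octa-1,4-dien-3-one F4. Conjugate hydrosilylation of the isopropenyl ketone (t-BuMe2SiH, RhCl(PPh3)3 cat.) should then deliver the silyl enol ether regiospecifically and return to the route at 6.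

Step 15. The liberated amine may promote reversible methylene transfer (retro-Michael opening of the bridges already present), which would scramble the ring sequence; O-alkylation may also compete with C-alkylation. Fallback setting out from 20 and 27: amine-free, acid-catalysed condensation with aqueous formaldehyde (cat. H2SO4, AcOH, rt), using an excess of 27 and separating the symmetrical by-products. This should give 30 directly and makes no new compound (F0).

**Further compounds**
F1 | step 9 | 2-butanoyl-3,5-dihydroxy-4,4-dimethylcyclohexa-2,5-dien-1-one | CCCC(=O)C1=C(O)C(C)(C)C(O)=CC1=O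
F2 | step 9 | 2-butanoyl-6-[(dimethylamino)methyl]-3,5-dihydroxy-4,4-dimethylcyclohexa-2,5-dien-1-one | CCCC(=O)C1=C(O)C(C)(C)C(O)=C(CN(C)C)C1=O
F3 | step 3 | 2-methyloct-1-en-4-yn-3-one | CCCC#CC(=O)C(C)=C
F4 | step 3 | (4E)-2-methyl-5-(pyrrolidin-1-yl)octa-1,4-dien-3-one | CCC/C(=C\C(=O)C(C)=C)N1CCCC1
F0 | step 15 | none | none
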